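## Retrosynthetic overview

1. Target ⇐ hydroxy diester ⇐ ring-A ketone: ester hydrolysis, and hydride delivery to C2 from the α face (the axial 2β-hydroxyl lies between the axial methyls on C4 and C10).
2. Keto decalin ⇐ acyclic enyne in one cationic cascade of a terminal alkyne (C8≡C17), an E-trisubstituted alkene (C9=C10) and a silyl enol ether (C1=C2). Ring B closes first (C8–C9), ring A last (C1–C10).
3. Enabling feature: the methyl-bearing ring-fusion carbon C10, shared by rings A and B, is flanked in ring B by the exocyclic methylene C8=C17 and in ring A by C1–C2(O). The methylene is the footprint of an alkyne, C10 of a tertiary cation and C2–O of an enol ether, and all three π-systems sit on one chain that branches at C5.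
4. Acyclic precursor ⇐ α,α-disubstituted γ-lactone (a temporary ring tying the C18 carboxyl to a sacrificial oxygen on C2). An orthoester Claisen rearrangement of a (Z)-allylic alcohol with the orthoester of (S)-γ-valerolactone sets quaternary C4, C5 and the E-alkene together.
5. Allylic alcohol ⇐ (Z)-α-iodoalkene (from a silylated pentynal) + a C7 aldehyde cut from methyl geranate, which supplies the E-enoate of the side chain.

Key step: step 11

Remark: positions are given in labdane numbering (C17 = exocyclic methylene carbon, C18 = carboxyl carbon on C4, C19 and C20 = methyls on C4 and C10); the SMILES is read as 2β-hydroxy, 4α-carboxy (equatorial), 4β- and 10β-methyl, 5α-H, 9α-H, and methyl geranate is assumed to be at hand as the pure 2E isomer.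

## Route

Step 1
Reactants: 1 methyl (2E)-3,7-dimethylocta-2,6-dienoate (methyl geranate)
Product: 2 methyl (2E)-3-methyl-6-oxohex-2-enoate
Conditions: O3 (1 equiv), CH2Cl2/pyridine, −78 °C; Me2S, −78 °C → rt
Reagents that add atoms: ozone, O=[O+][O-]
Why: Ozonolysis with reductive work-up should cleave only the electron-rich 6,7-alkene, the conjugated enoate reacting far more slowly, so that the E-enoate of the future side chain (C11–C16) is taken over unchanged from geranate.

Step 2
Reactants: 3 5-(trimethylsilyl)pent-4-yn-1-ol
Product: 4 5-(trimethylsilyl)pent-4-ynal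
Conditions: TEMPO (10 mol%), PhI(OAc)2, CH2Cl2, rt
Reagents that add atoms: none
Why: TEMPO (oxoammonium) oxidation of a primary alcohol should stop at the aldehyde and is compatible with the silylalkyne.

Step 3
Reactants: 4 5-(trimethylsilyl)pent-4-ynal; 5 ethyl(triphenyl)phosphonium iodide
Product: 9 [(5Z)-6-iodohept-5-en-1-yn-1-yl](trimethyl)silane, via ethylidenetriphenylphosphorane 6 (not isolated), via (1-iodoethyl)triphenylphosphonium iodide 7 (not isolated), via (1-iodoethylidene)triphenylphosphorane 8 (not isolated)
Conditions: 5, n-BuLi, THF, 0 °C; I2, −78 °C; NaN(SiMe3)2, −20 °C; 4, −78 °C → rt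
Reagents that add atoms: iodine, [I][I]
Why: Stork–Zhao-type Wittig olefination with the α-iodo ylide, which under kinetic control is expected to give the (Z)-2-iodoalk-2-ene with iodine cis to the chain.

Step 4
Reactants: 9 [(5Z)-6-iodohept-5-en-1-yn-1-yl](trimethyl)silane; 2 methyl (2E)-3-methyl-6-oxohex-2-enoate
Product: 12 methyl (2E,6R,7Z)-6-hydroxy-3,7-dimethyl-12-(trimethylsilyl)dodeca-2,7-dien-11-ynoate, via alkenyllithium 10 (not isolated), via alkenylzinc bromide 11 (not isolated)
Conditions: 9, t-BuLi (2 equiv), Et2O, −78 °C; ZnBr2, −78 → 0 °C; (Et2NCH2)2, (−)-MIB (10 mol%), toluene; 2, 0 °C; aqueous NH4Cl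
Reagents that add atoms: none
Why: Catalytic enantioselective alkenylzinc addition to an aldehyde, in which iodine–lithium exchange and transmetalation retain the Z geometry and the amino alcohol (−)-MIB is expected to direct the alkenyl group to the Si face of the aldehyde, setting the 6R carbinol (C9 in labdane numbering) whose chirality is later relayed to C5.

Step 5
Reactants: 13 (5S)-5-methyloxolan-2-one ((S)-γ-valerolactone)
Product: 15 (3RS,5S)-3,5-dimethyloxolan-2-one, via lithium enolate 14 (not isolated)
Conditions: LiN(i-Pr)2, THF, −78 °C; MeI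
Reagents that add atoms: iodomethane, CI
Why: Lactone enolate methylation introduces the future C19 methyl, and the configuration of the new centre does not matter because this carbon becomes trigonal again in step 7.

Step 6
Reactants: 15 (3RS,5S)-3,5-dimethyloxolan-2-one
Product: 17 (5S)-2,2-diethoxy-3,5-dimethyloxolane, via O-ethyl lactonium tetrafluoroborate 16 (not isolated)
Conditions: Et3OBF4, CH2Cl2, rt; NaOEt, EtOH, −78 → 0 °C
Reagents that add atoms: triethyloxonium tetrafluoroborate, CC[O+](CC)CC.F[B-](F)(F)F; sodium ethoxide, CC[O-].[Na+]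
Why: O-Ethylation of the lactone carbonyl by the Meerwein salt followed by ethoxide capture of the dialkoxycarbenium ion is the standard preparation of a lactone orthoester.

Step 7
Reactants: 12 methyl (2E,6R,7Z)-6-hydroxy-3,7-dimethyl-12-(trimethylsilyl)dodeca-2,7-dien-11-ynoate; 17 (5S)-2,2-diethoxy-3,5-dimethyloxolane
Product: 19 methyl (2E,6E,8R)-8-[(3R,5S)-3,5-dimethyl-2-oxooxolan-3-yl]-3,7-dimethyl-12-(trimethylsilyl)dodeca-2,6-dien-11-ynoate, via cyclic ketene acetal 18 (not isolated)
Conditions: 17 (3 equiv), EtCO2H (10 mol%), xylene, 140 °C, EtOH distilled off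
Reagents that add atoms: none
Why: Orthoester (Johnson–)Claisen rearrangement through a chair in which the five-membered ring fixes the ketene acetal geometry (C3 trans and the methyl cis to the allylic oxygen), the C9 substituent is equatorial and the Z-substituent axial, so that the carbinol chirality is transferred to C5, the quaternary C4 is set relative to it, the new C9=C10 alkene is E and the allyl unit enters trans to the ring methyl of the matched (S)-lactone.

Step 8
Reactants: 19 methyl (2E,6E,8R)-8-[(3R,5S)-3,5-dimethyl-2-oxooxolan-3-yl]-3,7-dimethyl-12-(trimethylsilyl)dodeca-2,6-dien-11-ynoate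
Product: 21 (2E,6E,8R,9R)-8-(but-3-yn-1-yl)-3,7,9-trimethyl-9-(2-oxopropyl)deca-2,6-dienedioic acid, via dilithium hydroxy dicarboxylate 20 (not isolated)
Conditions: LiOH, THF/MeOH/H2O, 50 °C; TEMPO (20 mol%), PhI(OAc)2, MeCN/H2O, 0 °C → rt; aqueous HCl
Reagents that add atoms: lithium hydroxide, [Li+].[OH-]
Why: Saponification opens the lactone, hydrolyses the methyl ester and removes the alkyne silyl group, and TEMPO oxidation of the freed secondary alcohol at the carboxylate stage (where relactonization is impossible) gives the methyl ketone, erasing the sacrificial C2 stereocentre.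

Step 9
Reactants: 21 (2E,6E,8R,9R)-8-(but-3-yn-1-yl)-3,7,9-trimethyl-9-(2-oxopropyl)deca-2,6-dienedioic acid
Product: 22 dimethyl (2E,6E,8R,9R)-8-(but-3-yn-1-yl)-3,7,9-trimethyl-9-(2-oxopropyl)deca-2,6-dienedioate
Conditions: MeI, K2CO3, DMF, rt
Reagents that add atoms: iodomethane, CI
Why: SN2 O-alkylation of both carboxylates gives the dimethyl ester without touching the ketone or the stereocentres.

Step 10
Reactants: 22 dimethyl (2E,6E,8R,9R)-8-(but-3-yn-1-yl)-3,7,9-trimethyl-9-(2-oxopropyl)deca-2,6-dienedioate
Product: 23 dimethyl (2E,6E,8R,9R)-8-(but-3-yn-1-yl)-9-{2-[(tert-butyldimethylsilyl)oxy]prop-2-en-1-yl}-3,7,9-trimethyldeca-2,6-dienedioate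
Conditions: TBSOTf, Et3N, CH2Cl2, −78 → 0 °C
Reagents that add atoms: tert-butyldimethylsilyl trifluoromethanesulfonate, CC(C)(C)[Si](C)(C)OS(=O)(=O)C(F)(F)F
Why: Soft enolization and O-silylation of the methyl ketone should take place at the methyl group (C1), because the other α-carbon (C3) is neopentylic next to the quaternary C4, which gives the 2-silyloxyallyl terminator.

Step 11
Reactants: 23 dimethyl (2E,6E,8R,9R)-8-(but-3-yn-1-yl)-9-{2-[(tert-butyldimethylsilyl)oxy]prop-2-en-1-yl}-3,7,9-trimethyldeca-2,6-dienedioate
Product: 24 methyl (1R,4aR,5S,8aR)-5-[(3E)-5-methoxy-3-methyl-5-oxopent-3-en-1-yl]-1,4a-dimethyl-6-methylidene-3-oxodecahydronaphthalene-1-carboxylate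
Conditions: Ph3PAuNTf2 (5 mol%), t-BuOH (2 equiv), CH2Cl2, −20 °C → rt
Reagents that add atoms: none
Why: Proposed new method: cationic monovalent gold π-activates the terminal alkyne, the E-alkene attacks it through C9 (C8–C9 bond, ring B; 6-exo-dig with respect to the alkyne, endo with respect to the alkene) because the positive charge then sits on the tertiary methyl-bearing C10 (cyclopropyl gold carbene or tertiary cation), and C1 of the silyl enol ether captures C10 from the opposite face (C1–C10 bond, ring A; 6-endo-trig with respect to the enol ether, chair), after which silyl transfer to t-BuOH unveils the C2 ketone and the released proton cleaves the C17–Au bond to give the exocyclic methylene. The closest known reaction types are the gold-catalysed cyclization of 1,6-enynes with capture of a nucleophile at the more substituted alkene carbon (alkoxy- and carbocyclization giving a six-membered ring with an exocyclic methylene), gold-initiated enyne polycyclization and cationic polyene cyclizations terminated by silyl enol ethers; their combination in one bicyclization has not been shown on this substrate class. The new stereocentres C9 and C10 arise from stereospecific anti addition of C8 and C1 across the E-alkene, which puts the side chain equatorial on C9 and the methyl axial on C10. Their sense relative to C5 is set by the chair–chair array in which the bulky C4 substituent is equatorial on the forming ring B, so that the two tethers reach opposite faces of the alkene and the ring fusion becomes trans (H5 anti to the C10 methyl). The step needs six- over five-membered enyne closure (secured by the methyl on C10), termination by C1 instead of proton loss, lactonization by the C18 ester or attack of the enoate (secured by the high nucleophilicity of the enol ether, the reversible participation of a methyl ester and the electron-poor enoate), and survival of the enol ether until the cascade starts (neutral catalyst, a bulky alcohol as the only proton source).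

Step 12
Reactants: 24 methyl (1R,4aR,5S,8aR)-5-[(3E)-5-methoxy-3-methyl-5-oxopent-3-en-1-yl]-1,4a-dimethyl-6-methylidene-3-oxodecahydronaphthalene-1-carboxylate
Product: 25 methyl (1R,3S,4aR,5S,8aR)-3-hydroxy-5-[(3E)-5-methoxy-3-methyl-5-oxopent-3-en-1-yl]-1,4a-dimethyl-6-methylidenedecahydronaphthalene-1-carboxylate
Conditions: LiBH(s-Bu)3, THF, −78 °C; H2O
Reagents that add atoms: none
Why: Hydride reduction of the ring-A ketone with a bulky trialkylborohydride, in which the β face of C2 is shielded by the two syn-axial methyls on C4 and C10 so that hydride should enter from the α face and give the axial 2β-alcohol (3S in the systematic name).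

Step 13
Reactants: 25 methyl (1R,3S,4aR,5S,8aR)-3-hydroxy-5-[(3E)-5-methoxy-3-methyl-5-oxopent-3-en-1-yl]-1,4a-dimethyl-6-methylidenedecahydronaphthalene-1-carboxylate
Product: 26 (1R,3S,4aR,5S,8aR)-5-[(3E)-4-carboxy-3-methylbut-3-en-1-yl]-3-hydroxy-1,4a-dimethyl-6-methylidenedecahydronaphthalene-1-carboxylic acid
Conditions: KOH, EtOH/H2O, 100 °C (sealed tube); aqueous HCl
Reagents that add atoms: potassium hydroxide, [K+].[OH-]
Why: Saponification of both methyl esters, with forcing conditions for the hindered equatorial ester on C4, should leave the stereocentres, the exocyclic methylene and the E-enoate (protected as its carboxylate) untouched.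

## Compound list

1 | methyl (2E)-3,7-dimethylocta-2,6-dienoate (methyl geranate) | CC(C)=CCC/C(C)=C/C(=O)OC | starting material
2 | methyl (2E)-3-methyl-6-oxohex-2-enoate | O=CCC/C(C)=C/C(=O)OC | intermediate
3 | 5-(trimethylsilyl)pent-4-yn-1-ol | C[Si](C)(C)C#CCCCO | starting material
4 | 5-(trimethylsilyl)pent-4-ynal | C[Si](C)(C)C#CCCC=O | intermediate
5 | ethyl(triphenyl)phosphonium iodide | CC[P+](c1ccccc1)(c1ccccc1)c1ccccc1.[I-] | starting material
6 | ethylidenetriphenylphosphorane | CC=P(c1ccccc1)(c1ccccc1)c1ccccc1 | intermediate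
7 | (1-iodoethyl)triphenylphosphonium iodide | CC(I)[P+](c1ccccc1)(c1ccccc1)c1ccccc1.[I-] | intermediate
8 | (1-iodoethylidene)triphenylphosphorane | CC(I)=P(c1ccccc1)(c1ccccc1)c1ccccc1 | intermediate
9 | [(5Z)-6-iodohept-5-en-1-yn-1-yl](trimethyl)silane | C[Si](C)(C)C#CCC/C=C(C)\I | intermediate
10 | [7-(trimethylsilyl)hept-2-en-6-yn-2-yl]lithium, lithium cis to the chain | C[Si](C)(C)C#CCC/C=C(C)\[Li] | intermediate
11 | bromo[7-(trimethylsilyl)hept-2-en-6-yn-2-yl]zinc, zinc cis to the chain | C[Si](C)(C)C#CCC/C=C(C)\[Zn]Br | intermediate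
12 | methyl (2E,6R,7Z)-6-hydroxy-3,7-dimethyl-12-(trimethylsilyl)dodeca-2,7-dien-11-ynoate | C[Si](C)(C)C#CCC/C=C(C)\[C@H](O)CC/C(C)=C/C(=O)OC | intermediate
13 | (5S)-5-methyloxolan-2-one ((S)-γ-valerolactone) | C[C@H]1CCC(=O)O1 | starting material
14 | lithium (5S)-5-methyl-4,5-dihydrofuran-2-olate | C[C@H]1CC=C([O-])O1.[Li+] | intermediate
15 | (3RS,5S)-3,5-dimethyloxolan-2-one (epimers at C3) | C[C@H]1CC(C)C(=O)O1 | intermediate
16 | (5S)-2-ethoxy-3,5-dimethyl-4,5-dihydro-3H-furan-1-ium tetrafluoroborate | CCOC1=[O+][C@@H](C)CC1C.F[B-](F)(F)F | intermediate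
17 | (5S)-2,2-diethoxy-3,5-dimethyloxolane (epimers at C3) | C[C@H]1CC(C)C(OCC)(OCC)O1 | intermediate
18 | methyl (2E,6R,7Z)-6-{[(5S)-3,5-dimethyl-4,5-dihydrofuran-2-yl]oxy}-3,7-dimethyl-12-(trimethylsilyl)dodeca-2,7-dien-11-ynoate | CC1=C(O[C@H](CC/C(C)=C/C(=O)OC)/C(C)=C\CCC#C[Si](C)(C)C)O[C@@H](C)C1 | intermediate
19 | methyl (2E,6E,8R)-8-[(3R,5S)-3,5-dimethyl-2-oxooxolan-3-yl]-3,7-dimethyl-12-(trimethylsilyl)dodeca-2,6-dien-11-ynoate | C[Si](C)(C)C#CCC[C@@H]([C@@]1(C)C[C@H](C)OC1=O)/C(C)=C/CC/C(C)=C/C(=O)OC | intermediate
20 | dilithium (2E,6E,8R,9R)-8-(but-3-yn-1-yl)-9-[(2S)-2-hydroxypropyl]-3,7,9-trimethyldeca-2,6-dienedioate | [Li+].[Li+].C#CCC[C@@H]([C@@](C)(C[C@H](C)O)C(=O)[O-])/C(C)=C/CC/C(C)=C/C(=O)[O-] | intermediate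
21 | (2E,6E,8R,9R)-8-(but-3-yn-1-yl)-3,7,9-trimethyl-9-(2-oxopropyl)deca-2,6-dienedioic acid | C#CCC[C@@H]([C@@](C)(CC(C)=O)C(=O)O)/C(C)=C/CC/C(C)=C/C(=O)O | intermediate
22 | dimethyl (2E,6E,8R,9R)-8-(but-3-yn-1-yl)-3,7,9-trimethyl-9-(2-oxopropyl)deca-2,6-dienedioate | C#CCC[C@@H]([C@@](C)(CC(C)=O)C(=O)OC)/C(C)=C/CC/C(C)=C/C(=O)OC | intermediate
23 | dimethyl (2E,6E,8R,9R)-8-(but-3-yn-1-yl)-9-{2-[(tert-butyldimethylsilyl)oxy]prop-2-en-1-yl}-3,7,9-trimethyldeca-2,6-dienedioate | C#CCC[C@@H]([C@@](C)(CC(=C)O[Si](C)(C)C(C)(C)C)C(=O)OC)/C(C)=C/CC/C(C)=C/C(=O)OC | intermediate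
24 | methyl (1R,4aR,5S,8aR)-5-[(3E)-5-methoxy-3-methyl-5-oxopent-3-en-1-yl]-1,4a-dimethyl-6-methylidene-3-oxodecahydronaphthalene-1-carboxylate | C=C1CC[C@@H]2[C@](C)(CC(=O)C[C@@]2(C)C(=O)OC)[C@H]1CC/C(C)=C/C(=O)OC | intermediate
25 | methyl (1R,3S,4aR,5S,8aR)-3-hydroxy-5-[(3E)-5-methoxy-3-methyl-5-oxopent-3-en-1-yl]-1,4a-dimethyl-6-methylidenedecahydronaphthalene-1-carboxylate | C=C1CC[C@@H]2[C@](C)(C[C@H](O)C[C@@]2(C)C(=O)OC)[C@H]1CC/C(C)=C/C(=O)OC | intermediate
26 | (1R,3S,4aR,5S,8aR)-5-[(3E)-4-carboxy-3-methylbut-3-en-1-yl]-3-hydroxy-1,4a-dimethyl-6-methylidenedecahydronaphthalene-1-carboxylic acid | C=C1CC[C@@H]2[C@](C)(C[C@H](O)C[C@@]2(C)C(=O)O)[C@H]1CC/C(C)=C/C(=O)O | target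

## Step count and risks

Total step count: 13. Longest linear sequence: 10 steps (steps 2, 3, 4, 7, 8, 9, 10, 11, 12, 13).

**Step 11 (carries the label).** What may go wrong: the C10 cation may be intercepted by proton loss or by the ester carbonyl before the enol ether closes ring A; the enol ether may be protodesilylated before the cascade starts; the enyne may close to a five- instead of a six-membered ring.
Fallback with known chemistry, closing the two rings in separate operations, from 22 back to 24. Gold-catalysed methoxycyclization of the 1,6-enyne in 22 (Ph3PAuNTf2, MeOH, rt; a known alkoxycyclization in which methanol adds to the more substituted alkene carbon, anti to the new C8–C9 bond) should give the monocyclic tertiary methyl ether F1. This already carries ring B, the exocyclic methylene and the C9 stereocentre. TBSOTf/Et3N converts its methyl ketone into the silyl enol ether F2. TiCl4 (CH2Cl2, −78 °C) then ionizes the tertiary ether and the enol ether alkylates the cation (Mukaiyama-type SN1 alkylation of a silyl enol ether, chair closure with the C4 substituent equatorial), which returns to 24.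

**Step 7.** What may go wrong: slow rearrangement through a congested chair that forms a quaternary centre, with competing ionization or elimination of the allylic orthoester exchange intermediate, and erosion of the C4 selectivity through a boat pathway.
Fallback from 12 back to 19. Orthoester Claisen rearrangement of 12 with triethyl orthopropionate (EtCO2H, 140 °C) gives the ethyl ester F3, with C5 and the E-alkene set as before but C4 as a mixture. Its lithium enolate (LiN(i-Pr)2, THF, −78 °C) is alkylated with (S)-methyloxirane in the presence of Et2AlCl, and the resulting γ-alkoxide lactonizes with loss of ethanol to 19. The C4 epimer from attack on the other enolate face would have to be separated.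

**Step 4.** What may go wrong: insufficient facial selectivity in the alkenylzinc addition, through a background addition promoted by lithium salts or an unexpected sense of induction.
Fallback from 9 and 2 back to 12. Nozaki–Hiyama–Kishi coupling of 9 with 2 (CrCl2, NiCl2 catalytic, DMSO) gives the racemic allylic alcohol F4. Dess–Martin oxidation gives the (Z)-enone F5. Corey–Bakshi–Shibata reduction with the (S)-oxazaborolidine and BH3·SMe2, in which the branched alkenyl group acts as the large substituent, should return the (6R)-alcohol 12.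

## Further compounds

F1 | step 11 | monocyclic tertiary methyl ether: ring B closed by the C8–C9 bond with exocyclic methylene, OMe on C10 anti to the C8–C9 bond, methyl ketone and both methyl esters intact | C=C1CC[C@@H]([C@@](C)(CC(C)=O)C(=O)OC)[C@](C)(OC)[C@H]1CC/C(C)=C/C(=O)OC
F2 | step 11 | tert-butyldimethylsilyl enol ether of F1 (2-silyloxyallyl group on C4) | C=C1CC[C@@H]([C@@](C)(CC(=C)O[Si](C)(C)C(C)(C)C)C(=O)OC)[C@](C)(OC)[C@H]1CC/C(C)=C/C(=O)OC
F3 | step 7 | ethyl ester from the orthopropionate Claisen rearrangement of 12 (C5 and the E-alkene as in 19, epimers at C4) | CCOC(=O)C(C)[C@H](CCC#C[Si](C)(C)C)/C(C)=C/CC/C(C)=C/C(=O)OC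
F4 | step 4 | methyl (2E,7Z)-6-hydroxy-3,7-dimethyl-12-(trimethylsilyl)dodeca-2,7-dien-11-ynoate (racemic 12) | C[Si](C)(C)C#CCC/C=C(C)\C(O)CC/C(C)=C/C(=O)OC
F5 | step 4 | methyl (2E,7Z)-3,7-dimethyl-6-oxo-12-(trimethylsilyl)dodeca-2,7-dien-11-ynoate | C[Si](C)(C)C#CCC/C=C(C)\C(=O)CC/C(C)=C/C(=O)OC
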